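The amber run has lost more substrate than it shows as target, 11.6% against 8.8% at 120 s, and before you ask for yields you can read that loss of substrate as a clock and count turnovers.

| flask | substrate | reagent | remark | time |
|---|---|---|---|---|
| amber | 0.98 M | 0.98 M | run made earlier |  |
| summer | 0.49 M | 0.980 M |  | 10 min |
| midnight | 0.49 M | 0.980 M |  | 25 min |

amber run (percent of the substrate charged)

| time / s | side product / % | substrate / % | isomer of the product / % | target / % |
|---|---|---|---|---|
| 15.0 | 0.2 | 99.1 | 0 | 1.8 |
| 30.0 | 0.4 | 97.2 | 0 | 2.7 |
| 50.0 | 1.2 | 96.1 | 0 | 3.4 |
| 60.0 | 0.2 | 95.5 | 0 | 5.0 |
| 80.0 | 0.8 | 92.1 | 0 | 7.5 |
| 90.0 | 1.1 | 90.4 | 0 | 6.7 |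
| 120 | 1.9 | 88.4 | 0.2 | 8.8 |

(each reading ± 0.5 percentage points)

- a species is counted by the substrate in it: one side product counts as two
- the numbers in the tables scatter by 0.5 percentage points (one standard deviation)
- a reading of substrate is of its free form alone

- which of these there is most of at the end, counted by the substrate in it, summer (side product / isomer of the product / target / substrate)
- which of these there is most of at the end, counted by the substrate in it, midnight (side product / isomer of the product / target / substrate)
- final amount of the leader among these, as a percentage of the substrate charged, in summer
- final amount of the leader among these, as a percentage of the substrate charged, in midnight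

1. The first instants. Summer and midnight start at c(reagent) 0.980 M, the same as amber, with twice the c(substrate) in reagent, and as my own assumption, which these charges do not prove, I treat the loss of substrate as pseudo-first-order at a rate carried over from amber. The last amber reading of substrate, 88.4%, gives 0.0616 min⁻¹ as the turnover rate, the logarithm of charged over remaining substrate per minute at this starting c(reagent); it is a reading and carries the scatter of 0.5 percentage points.

2. The middle. At 5.00 min my count for the summer flask stands at 0.308 turnovers, which gives 73.5% substrate, and here you should watch the side product, which in amber read 0.2% first and 1.9% last, while the isomer of the product first showed at 0.2%.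

3. The end. By my count summer reaches 0.616 turnovers and keeps 54.0% substrate, while midnight reaches 1.54 and keeps 21.4%. Target held 75.9% of the amber loss, as read, and that share gives midnight target 59.7% as my rough guess, more than its substrate of 21.4%. In summer the same share gives target 34.9%, less than its substrate of 54.0%, so I name substrate in summer and target in midnight.

4. The forecast, reckoning “first order in both substrate and reagent”, names substrate at 64% for summer, above my 54.0%, and target at 46% for midnight, below my rough guess.

The flasks give substrate at 52.4% in summer and target at 40.4% in midnight.

    substrate ⇌ other conformer (K = 0.760, k = 0.00687 min⁻¹)
    substrate + reagent → target (k = 0.0554 M⁻¹ min⁻¹)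
    reagent + other conformer → isomer of the product (k = 0.192 M⁻¹ min⁻¹)
    substrate + target → side product (k = 0.109 M⁻¹ min⁻¹)

Summer's substrate stands at 52.4% against the count's 54.0%, and midnight's at 19.6% against 21.4%, though midnight's reagent is down to 68% of its charge, while midnight target falls below my rough guess with side product at 32.0%. Now read the summer flask at 40 min: the same rate counts 2.47 turnovers and gives 8.46% substrate. That flask holds 7.45% substrate, with side product at 40.3% and target in the lead at 43.0%.

The runs are simulated for substances that don't exist; the scatter is artificial.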